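The earlier runs and the new flask stem from a simulated flask for substances that don't exist, noise included.

**Choosing a ratio.** If the share of target hung on one thing, I reasoned, it was the ratio of side product to target at the asked time, so I counted everything as a fraction of the charge and started there. The share, the selectivity of a flask, follows from that ratio at once.

| flask | substrate | catalyst | remark | time |
|---|---|---|---|---|
| south | 0.058 M | 0.1 mol% | run made earlier |  |
| north | 0.97 M | 0.1 mol% | run made earlier |  |
| ochre | 0.050 M | 0.1 mol% |  | 2.0 h |
| blue | 0.10 M | 0.1 mol% |  | 2.0 h |
| grey | 0.20 M | 0.1 mol% |  | 2.0 h |
| red | 0.40 M | 0.1 mol% |  | 2.0 h |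
| teal | 0.80 M | 0.1 mol% |  | 2.0 h |

| run | time / min | target / % | side product / % |
|---|---|---|---|
| south | 15.0 | 11.8 | 1.9 |
| south | 30.0 | 19.2 | 4.7 |
| south | 50.0 | 22.0 | 5.3 |
| south | 60.0 | 25.0 | 4.3 |
| south | 80.0 | 25.8 | 6.1 |
| south | 90.0 | 26.9 | 6.6 |
| south | 120 | 27.4 | 8.5 |
| north | 15.0 | 30.6 | 0.7 |
| north | 30.0 | 29.5 | 0.7 |
| north | 50.0 | 29.2 | 0.9 |
| north | 60.0 | 30.7 | 1.3 |
| north | 80.0 | 29.1 | 2.7 |
| north | 90.0 | 28.8 | 1.8 |
| north | 120 | 29.3 | 1.3 |

(readings scatter by 0.5 percentage points)

- share of target in all that became target or side product for ochre, blue, grey, red, teal, in this order
- the course of these numbers from the first flask to the last (rises, then falls / rises all the way / falls all the way / falls, then rises / hardly changes)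

- a reading or a percentage of target counts all its forms, free or not
- "hardly changes" means that all values lie within two and a half points (for a concentration: within two and a half percent of the largest)

**First way.** At 120 min the ratio read 0.310 in the south run and 0.0444 in the north run. I took the fall of its logarithm per unit logarithm of the charge, 0.690, and called this the leak slope. Run from south along that slope, the share came to 74.4% in ochre, 88.3% in grey and 95.2% in teal. The north side reading in it carries a scatter of 0.5 percentage points.

**Second way.** Then I reckoned from rates, setting the north run aside. With the loading fixed, catalyst grows with the charge, so the making of target should grow in proportion, while a first-order leak keeps its pace, and the slope should be one. From south this gave 73.5% in ochre, close to the first way, but that is no check, since ochre lies beside south and both ways start from the south ratio. In teal it gave 97.8%, and there the ways parted.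

**Finding the cheat.** I held the second way against the north run. It allowed that run 0.0185 of its target as side product, or 0.542% at 120 min, yet the north side readings from 60.0 min on averaged 1.78%, a gap of 1.2 points where one reading scatters by 0.5 points. North target stood at 30.6% at 15.0 min and 29.3% at the end, so the ratio in the north run was no longer one of starting rates. The leak slope rests on the single north reading 1.3%, lower than that average, so I carried it as a reading and no more. I kept the first way, with a share that rises all the way.

**The forecast.** It gave 76%, 83.2%, 88.1%, 91.5% and 94.2%, rises all the way, holding that “Side product is a slow leak, and its percentage falls as concentration rises”. My ochre stood lower and my teal higher.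

**The flask.** The row came out 75.9%, 81.2%, 88.3%, 93.1% and 95.5%: rises all the way. With the leak slope, ochre's target of 26.2% implied 9.02% side product against 8.33% found, and teal's 30.1%, crystals counted in, implied 1.52% against 1.43%.

    substrate + catalyst ⇌ catalyst + target (K = 2.00, k = 12000 L mol⁻¹ h⁻¹)
    substrate → side product (k = 0.130 h⁻¹)
    crystals ⇌ target, rate k3*(cs3 - [target]) while solid is left; crystals form when [target] > cs3 (solubility = 30.0 mM, k = 3.20 h⁻¹)
    2 substrate → homo dimer (k = 18.0 L mol⁻¹ h⁻¹)

**Where substrate went.** In ochre at 0.318 h, substrate went to target, forward step alone, at 0.63 of the rate at which it went to homo dimer. At 2.00 h ochre held target at 26.2% and homo dimer, every dimer counted as two substrate, at 52.3%.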